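**Strategy.** Ring B is cut at C3–C3a and C7a–O1. The feature exploited is the C3a–C7a edge of ring A, which carries C3 and O1 side by side, with the C7 methoxy group flanking C7a. An ortho-methoxy aryl iodide and the C3–C2–O1 unit of a cis-epoxide map onto this edge. One palladium/norbornene annulation joins 4-iodo-3-methoxybenzaldehyde to the (2R,3S)-cis-1-aryl-2-methyl epoxide. It forms both bonds and ring B, sets C3 by inversion and carries C2 over unchanged, giving the trans-dihydrobenzofuran. The C5 aldehyde then needs only ethylidenation, and the pivalate on ring C is removed last.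

Key step: step 4

Remark (labels): benzofuran numbering is used (O1, C2, C3, C3a, C4–C7, C7a); ring A is the benzo ring, ring B the dihydrofuran ring, ring C the 2-aryl ring.

Remark (assumption): the palladacycle is taken to open the epoxide directly, with a single inversion at the attacked carbon; the cis-epoxide is chosen on that basis.

Remark (design): the aryl iodide carries C5 at the aldehyde oxidation level, so no redox adjustment follows the annulation and the phenol stays masked until the final step. Compounds 1, 3, 7 and 9 are catalogue chemicals.

**Step 1**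
Reactants: 1 syringaldehyde
Product: 2 4-formyl-2,6-dimethoxyphenyl pivalate
Conditions: PivCl (1.2 equiv), Et3N (1.5 equiv), DMAP (5 mol%), CH2Cl2, 0 °C → rt
Reagents that add atoms: pivaloyl chloride, CC(C)(C)C(=O)Cl
Why: DMAP-catalysed O-acylation (nucleophilic acyl substitution) of the acidic phenol leaves the aldehyde untouched, and the hindered, electron-withdrawing pivalate masks the phenol against ylide and oxidant and later makes the benzylic epoxide carbon less prone to ionise.

**Step 2**
Reactants: 2 4-formyl-2,6-dimethoxyphenyl pivalate; 3 ethyltriphenylphosphonium bromide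
Product: 5 (Z)-2,6-dimethoxy-4-(prop-1-en-1-yl)phenyl pivalate, via ethylidenetriphenylphosphorane 4 (not isolated)
Conditions: 3, NaN(SiMe3)2, THF, 0 °C; then 2, −78 °C → rt
Reagents that add atoms: none
Why: Wittig reaction of a non-stabilised ylide under lithium-free conditions runs through the kinetically favoured cis-oxaphosphetane and should give mainly the (Z)-alkene, the aldehyde reacting far faster than the hindered aryl ester at −78 °C.

**Step 3**
Reactants: 5 (Z)-2,6-dimethoxy-4-(prop-1-en-1-yl)phenyl pivalate
Product: 6 2,6-dimethoxy-4-[(2R,3S)-3-methyloxiran-2-yl]phenyl pivalate (cis-epoxide)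
Conditions: (R,R)-N,N'-bis(3,5-di-tert-butylsalicylidene)-1,2-cyclohexanediaminomanganese chloride, (R,R)-(salen)MnCl (5 mol%), 4-phenylpyridine N-oxide (20 mol%), aq NaOCl (pH 11.3, Na2HPO4 buffer), CH2Cl2, 0 °C
Reagents that add atoms: sodium hypochlorite, [Na+].[O-]Cl
Why: Jacobsen–Katsuki epoxidation, for which cis-β-methylstyrenes are the best substrate class: side-on approach of the (Z)-alkene to the oxomanganese species of the (R,R)-catalyst should deliver oxygen to the face that gives the (2R,3S)-cis-oxide (benzylic carbon R), with the N-oxide additive and low temperature limiting leakage to the trans-epoxide, which would be removed on triethylamine-deactivated silica.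

**Step 4**
Reactants: 6 2,6-dimethoxy-4-[(2R,3S)-3-methyloxiran-2-yl]phenyl pivalate (1.5 equiv); 7 4-iodo-3-methoxybenzaldehyde
Product: 8 4-[(2S,3S)-5-formyl-7-methoxy-3-methyl-2,3-dihydro-1-benzofuran-2-yl]-2,6-dimethoxyphenyl pivalate (2,3-trans)
Conditions: Pd(OAc)2 (10 mol%), 2-dicyclohexylphosphino-2',6'-diisopropoxybiphenyl (20 mol%), isopropyl 5-norbornene-2-carboxylate (50 mol%), Cs2CO3 (2 equiv), NMP, 90 °C
Reagents that add atoms: none
Why: Proposed new method: oxidative addition of zerovalent palladium to the C–I bond of 7, norbornene insertion and ortho C–H palladation should give the aryl–norbornyl palladacycle (divalent palladium), whose SN2-type attack on the methyl-bearing carbon of 6 gives a tetravalent palladium alkoxide; reductive elimination then forms C3–C3a, β-carbon elimination releases the norbornene, and the aryl(alkoxo)palladium species closes ring B while Cs2CO3 takes up HI. The closest known reaction type is the palladium/norbornene (Catellani-type) annulation of aryl iodides with terminal epoxides to 2-substituted 2,3-dihydrobenzofurans; a 1,2-disubstituted epoxide has not been shown to react in this way. Ring B closes by C7a–O1 reductive elimination from a six-membered aryl(alkoxo)palladacycle, which contracts to the five-membered cyclic ether. C3 is the only new stereocentre and is fixed by backside opening of the enantiopure epoxide (inversion; it keeps the letter S only because the incoming aryl carbon ranks below C2), whereas the C2–O1 bond is never broken (its descriptor changes from R to S through the ranking of its substituents alone), so the cis-epoxide becomes the trans-(2S,3S) ring. The step needs attack at the methyl-bearing and not the benzylic carbon, a single inversion, and one ortho-alkylation only: the para-acyloxy and two meta-methoxy groups make ring C a poor cation stabiliser, the bulky palladacycle should prefer the carbon next to the small methyl group, carbonate instead of surplus epoxide scavenges HI so that little iodohydrin (the path to net retention) builds up, and the C7 methoxy group blocks the second ortho position and drives norbornene extrusion; the regiochemistry in particular remains unproven.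

**Step 5**
Reactants: 8 4-[(2S,3S)-5-formyl-7-methoxy-3-methyl-2,3-dihydro-1-benzofuran-2-yl]-2,6-dimethoxyphenyl pivalate; 9 5-(ethylsulfonyl)-1-phenyl-1H-tetrazole
Product: 11 4-[(2S,3S)-7-methoxy-3-methyl-5-[(E)-prop-1-en-1-yl]-2,3-dihydro-1-benzofuran-2-yl]-2,6-dimethoxyphenyl pivalate, via potassium 1-[(1-phenyl-1H-tetrazol-5-yl)sulfonyl]ethan-1-ide 10 (not isolated)
Conditions: KN(SiMe3)2 added to 8 + 9, DME, −60 °C → rt
Reagents that add atoms: none
Why: Julia–Kocienski olefination: addition of the metalated tetrazolyl sulfone to the non-enolisable aldehyde, Smiles rearrangement and loss of SO2 and the tetrazololate should give the conjugated (E)-propenyl arene preferentially, while the hindered pivalate and the C2 and C3 stereocentres (neither is deprotonated under these conditions) stay untouched at low temperature.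

**Step 6**
Reactants: 11 4-[(2S,3S)-7-methoxy-3-methyl-5-[(E)-prop-1-en-1-yl]-2,3-dihydro-1-benzofuran-2-yl]-2,6-dimethoxyphenyl pivalate
Product: 12 odoratisol A, 4-[(2S,3S)-7-methoxy-3-methyl-5-[(E)-prop-1-en-1-yl]-2,3-dihydro-1-benzofuran-2-yl]-2,6-dimethoxyphenol
Conditions: NaOMe (2 equiv), MeOH/THF, 0 °C → rt; then aq NH4Cl
Reagents that add atoms: none
Why: Methanolysis (transesterification) of the aryl ester releases the phenol because the 2,6-dimethoxyphenoxide is a good leaving group, and neither the (E)-alkene nor the trans-dihydrobenzofuran, whose 2,3-trans arrangement is also the thermodynamically preferred one, should be affected by methoxide at room temperature.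

**Compound list**

1 | syringaldehyde (4-hydroxy-3,5-dimethoxybenzaldehyde) | COc1cc(C=O)cc(OC)c1O | starting material
2 | 4-formyl-2,6-dimethoxyphenyl pivalate | COc1cc(C=O)cc(OC)c1OC(=O)C(C)(C)C | intermediate
3 | ethyltriphenylphosphonium bromide | CC[P+](c1ccccc1)(c1ccccc1)c1ccccc1.[Br-] | starting material
4 | ethylidenetriphenylphosphorane (not isolated) | CC=P(c1ccccc1)(c1ccccc1)c1ccccc1 | intermediate
5 | (Z)-2,6-dimethoxy-4-(prop-1-en-1-yl)phenyl pivalate | C/C=C\c1cc(OC)c(OC(=O)C(C)(C)C)c(OC)c1 | intermediate
6 | 2,6-dimethoxy-4-[(2R,3S)-3-methyloxiran-2-yl]phenyl pivalate (cis) | C[C@H]1[C@@H](c2cc(OC)c(OC(=O)C(C)(C)C)c(OC)c2)O1 | intermediate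
7 | 4-iodo-3-methoxybenzaldehyde | O=Cc1ccc(I)c(OC)c1 | starting material
8 | 4-[(2S,3S)-5-formyl-7-methoxy-3-methyl-2,3-dihydro-1-benzofuran-2-yl]-2,6-dimethoxyphenyl pivalate (trans) | O=Cc1cc(OC)c2c(c1)[C@H](C)[C@@H](c1cc(OC)c(OC(=O)C(C)(C)C)c(OC)c1)O2 | intermediate
9 | 5-(ethylsulfonyl)-1-phenyl-1H-tetrazole | CCS(=O)(=O)c1nnnn1-c1ccccc1 | starting material
10 | potassium 1-[(1-phenyl-1H-tetrazol-5-yl)sulfonyl]ethan-1-ide (not isolated) | C[CH-]S(=O)(=O)c1nnnn1-c1ccccc1.[K+] | intermediate
11 | 4-[(2S,3S)-7-methoxy-3-methyl-5-[(E)-prop-1-en-1-yl]-2,3-dihydro-1-benzofuran-2-yl]-2,6-dimethoxyphenyl pivalate | C/C=C/c1cc(OC)c2c(c1)[C@H](C)[C@@H](c1cc(OC)c(OC(=O)C(C)(C)C)c(OC)c1)O2 | intermediate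
12 | odoratisol A | C/C=C/c1cc(OC)c2c(c1)[C@H](C)[C@@H](c1cc(OC)c(O)c(OC)c1)O2 | target

**Step count and risks**

Total steps: 6. Longest linear sequence: 6 steps (1 → 2 → 5 → 6 → 8 → 11 → 12); 3, 7 and 9 are purchased.

Steps most likely to fail:

1. Step 4 (Proposed new method). Three processes may go wrong:
   - Ring opening may occur at the benzylic instead of the methyl-bearing epoxide carbon.
   - Stereochemical fidelity may be lost, through iodide-mediated pre-opening of the epoxide (net retention) or through benzylic ionisation with rearrangement to a carbonyl compound.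
   - The palladacycle may undergo reductive elimination before the sluggish internal epoxide has reacted.

   Fallback (known chemistry), setting out from 5 and coming back at 8: the (Z)-alkene 5 would be equilibrated with catalytic PdCl2(MeCN)2 in CH2Cl2 to the thermodynamically preferred (E)-2,6-dimethoxy-4-(prop-1-en-1-yl)phenyl pivalate F1. A Heck-type oxyarylation of F1 with 5-iodovanillin (4-hydroxy-3-iodo-5-methoxybenzaldehyde, COc1cc(C=O)cc(I)c1O; Pd(OAc)2, Ag2CO3, acetone, reflux) follows; this is an established entry to trans-2-aryl-3-methyl-2,3-dihydrobenzofurans. The aryl group adds to the methyl-bearing alkene carbon and the phenol oxygen to the benzylic carbon, which should give racemic trans-4-(5-formyl-7-methoxy-3-methyl-2,3-dihydro-1-benzofuran-2-yl)-2,6-dimethoxyphenyl pivalate F2. Preparative chromatography of F2 on a chiral stationary phase would deliver the (2S,3S)-enantiomer 8, from which steps 5 and 6 continue unchanged.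

2. Step 3. Stepwise collapse of the radical intermediate at manganese may leak to the trans-epoxide, and facial selectivity may be incomplete; both would end up as the wrong diastereomer or enantiomer after step 4. Fallback, setting out from 5 and coming back at 6: a change of the oxygen-transfer mechanism to a metal-free, concerted one, namely Shi epoxidation with a carbohydrate-derived oxazolidinone ketone of the series made for cis-alkenes. The ketone enantiomer would be the one that converts cis-β-methylstyrene into its (1R,2S)-oxide, used with KHSO5 (as 2KHSO5·KHSO4·K2SO4) and K2CO3 in DME/aqueous buffer at −10 °C. The chiral dioxirane transfers oxygen through a spiro transition state, so the alkene geometry is conserved and no trans-epoxide can form. No new compound is involved.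

3. Step 2. Z-selectivity may be incomplete with an aromatic aldehyde, and (E)-alkene carried forward would be converted into the trans-epoxide and hence the 2,3-cis ring. Fallback, setting out from 2 and coming back at 5: geometry is fixed by stereospecific cross-coupling instead of by a kinetic olefination. Dibromo-olefination of 2 (CBr4, PPh3, CH2Cl2, 0 °C) would give 4-(2,2-dibromoethenyl)-2,6-dimethoxyphenyl pivalate F3. Hydrogenolysis with Bu3SnH and catalytic Pd(PPh3)4 removes the bromine trans to the aryl group selectively and should give (Z)-4-(2-bromoethenyl)-2,6-dimethoxyphenyl pivalate F4. Negishi coupling of F4 with MeZnCl and catalytic Pd(PPh3)4 in THF, which proceeds with retention of alkene geometry, would return the (Z)-alkene 5.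

**Further compounds**

F1 | step 4 | (E)-2,6-dimethoxy-4-(prop-1-en-1-yl)phenyl pivalate | C/C=C/c1cc(OC)c(OC(=O)C(C)(C)C)c(OC)c1
F2 | step 4 | racemic trans-4-(5-formyl-7-methoxy-3-methyl-2,3-dihydro-1-benzofuran-2-yl)-2,6-dimethoxyphenyl pivalate (both enantiomers) | O=Cc1cc(OC)c2c(c1)[C@H](C)[C@@H](c1cc(OC)c(OC(=O)C(C)(C)C)c(OC)c1)O2.O=Cc1cc(OC)c2c(c1)[C@@H](C)[C@H](c1cc(OC)c(OC(=O)C(C)(C)C)c(OC)c1)O2
F0 | step 3 | none | none
F3 | step 2 | 4-(2,2-dibromoethenyl)-2,6-dimethoxyphenyl pivalate | COc1cc(C=C(Br)Br)cc(OC)c1OC(=O)C(C)(C)C
F4 | step 2 | (Z)-4-(2-bromoethenyl)-2,6-dimethoxyphenyl pivalate | Br/C=C\c1cc(OC)c(OC(=O)C(C)(C)C)c(OC)c1
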